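# Proposed total synthesis of callophycoic acid F by an ortho-quinone methide / allylic ylide (4+3) annulation

## Analysis of the target

Callophycoic acid F, compound 16, is a 2,5-dihydro-1-benzoxepine in which benzene ring A is fused at C5a–C9a to a seven-membered oxacycle, ring B (O1, C2H2, C3, C4H, C5H2), whose only alkene is C3=C4. C7, para to O1, carries the carboxylic acid, and C3 carries a (3E,7E)-4,8,12-trimethyltrideca-3,7,11-trienyl chain, that is, one methylene (C1′) followed by an (E,E)-farnesyl unit. There is no stereocentre; the only stereochemical elements are the two E-trisubstituted alkenes C3′=C4′ and C7′=C8′, which are independent of each other and can be bought ready-made in (2E,6E)-farnesyl building blocks. The most sensitive site is C5, which is both benzylic and allylic, so that acid, base or metal hydrides can move C3=C4 towards ring A or into the enol ether position. The allyl aryl ether O1–C2–C3=C4 can be ionised by low-valent metals, the 1,5-polyene chain cyclises under acid, and the free acid is incompatible with carbanions. The difficulty is to close a seven-membered ring with the alkene fixed at C3=C4, and then to join C1′ to C2′, a bond between two allylic carbons, without shifting or isomerising any of the four alkenes. The strategy rests on the observation that O1, C9a, C5a and C5 are the four atoms of the ortho-quinone methide of a 4-substituted phenol, and that C2–C3–C4 is a 2-substituted allyl unit whose central carbon needs only a one-carbon handle. A 2-(alkoxycarbonyl)allyl carbonate supplies exactly that unit, and its ester carbon becomes C1′.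

## Retrosynthetic reasoning

**16 from 15 (C2′–S).** The last bond removed is the C2′–sulfur bond of the sulfonyl acid 15. The sulfonyl group is a traceless activator that exists only to make C2′ nucleophilic. The forward step must replace C–S by C–H with the hydrogen delivered to C2′, so that C3′=C4′ neither moves nor loses its E geometry, and must leave the carboxylate and ring B alone.

**15 from 14 (C7–carboxyl).** The acid is disconnected at the C7–carboxyl bond and carried as the aryl bromide of 14. A bromide survives the hydride reduction, the bromination and the carbanion alkylation, which a free acid or a second ester would not. The carbonylation is placed after the alkylation, because an acid would quench the carbanion. It is placed before the desulfonylation, because the palladium hydride conditions of that step would strip the bromine.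

**14 from 10 and 12, through 13 (C1′–C2′).** Cutting C1′–C2′ divides the molecule into the ring with its one-carbon handle (bromide 10) and a C15 unit in which both E alkenes already exist (sulfone 12, deprotonated to 13). Cutting C2′–C3′ or C3′=C4′ would require building a trisubstituted E alkene, and cutting C3–C1′ would put a coupling on the ring alkene. The sulfone confines the nucleophilic reactivity of the farnesyl unit to its α-carbon, which answers the α/γ problem of allyl–allyl coupling.

**12 from 11 and 2 (C–S).** The sulfone 12 comes from (2E,6E)-farnesyl bromide 11 and the sulfinate 2 by a carbon–sulfur disconnection. The same salt 2 is used again for the ring precursor.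

**10 from 9 from 8 (functional group changes).** The bromide 10 is traced through the allylic alcohol 9 to the ester 8. The ester carbon of 8 is C1′, so the handle is installed in the ring-forming step at no extra cost.

**8 from 3 and 5, through 6 and 7 (C4–C5 and O1–C2).** This is the central disconnection. It cuts ring B into the two halves recognised in the analysis: the ortho-quinone methide 6, released from the sulfone 3, and the allylic ammonium ylide 7, formed from the carbonate 5 and an amine catalyst. It is made here for three reasons. Each half is one step from a purchasable compound. The C3=C4 alkene is produced by the elimination that releases the catalyst, so ring B arrives at its final oxidation level. The polarity of the partners (nucleophilic carbon onto the methide carbon, phenoxide onto the acrylate terminus) matches the two bonds to be formed. The forward reaction must make the ylide attack through its nitrogen-bearing carbon and must close the seven-membered ring in preference to a five-membered one.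

**3 from 1 and 2; 5 from 4.** The sulfone 3 comes from the benzylic alcohol 1 and the sulfinate 2 by benzylic C–S bond formation. The carbonate 5 comes from the hydroxymethyl acrylate 4 by O-acylation.

## Alternatives that were turned down

Alternative 1: Ring B is cut at C3–C4 and O1–C2 at the level of a fully unsaturated 1-benzoxepine. The vinylphenol A1, methyl 4-hydroxy-3-vinylbenzoate, and the silyl alkyne A2, which carries the whole chain, would be joined under [Cp*RhCl2]2 with Cu(OAc)2 as oxidant by vinyl C–H activation, alkyne insertion and C–O reductive elimination. This would give the 2-silyl-1-benzoxepine A3.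
- For: it is the most convergent plan. A2 is one step from 11, the ester sits on ring A of A1 from the start, and no sulfone or carbonylation is needed. On step count it is clearly stronger than the chosen route, by perhaps three steps.
- Against: A3 is at the wrong oxidation level. It has C2=C3 and C4=C5 and a silicon on the enol ether carbon C2. The silicon has to be removed, and the cyclic diene then has to take up hydrogen in a strictly 1,4 sense across C2 and C5. This must happen beside three trisubstituted chain alkenes, and any 1,2-reduction or over-reduction gives isomers that differ only in alkene position. The insertion regiochemistry depends entirely on the silyl group of A2, and a 2-vinylphenol such as A1 can divert to dearomatised spirocycles under the same catalysis.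
- Comparison: the chosen strategy is longer, but it delivers ring B with C3=C4 fixed by mechanism and needs no late selective reduction.

Alternative 2: Ring B is cut at O1–C9a and C5–C5a. Fluoride would release the chlorinated aryne from the silyl triflate A4. The oxygen of the vinyl oxirane A5 would add to C9a, and the aryl anion at C5a would attack the vinyl terminus with SN2′ opening of the oxirane. This would give the 6-chloro benzoxepine ester A6.
- For: both bonds to ring A form at once, C3=C4 arises directly, and chain and ester are already present in A6, so only dechlorination and ester hydrolysis remain. On the end game it is stronger than the chosen route, which still needs a carbonylation and a desulfonylation.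
- Against: the regiochemistry depends on a chlorine that must be built into the tetrasubstituted arene A4 and then removed from A6 beside four alkenes. A4 and A5 each take several steps. An oxirane oxygen is a weak partner for an aryne, and the zwitterion can collapse at an oxirane carbon to a five-membered ring. The fluoride also meets an ester.
- Comparison: the overall step count is no lower. The chosen strategy offers precursors one step from commercial materials and a ring closure whose regiochemistry follows from the polarity of the partners, with no removable directing atom.

Alternative 3: C3 is inserted into a six-membered ring. Dibromocarbene would add to the enol ether alkene of the chromene ester A7, methyl 4H-chromene-6-carboxylate, to give the gem-dibromocyclopropane A8. Silver-assisted electrocyclic opening of A8 in methanol would then give the 3-bromo-2-methoxy benzoxepine A9.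
- For: this ring expansion of cyclic enol ethers is dependable. The vinyl bromide of A9 would let the chain be attached at C3–C1′ by an sp2–sp3 coupling with the homofarnesyl borane A10. That coupling has no allylic regiochemistry problem and no sulfone to remove, and there it is stronger than the C1′–C2′ coupling chosen here.
- Against: A9 carries an acetal at C2 that must be reduced to a methylene. Ionisation gives an oxocarbenium ion in allylic conjugation with the bromoalkene. Hydride can then enter at C4 and move the alkene to C2=C3, or the aryloxy group can leave and open the ring. A7 and A10 each need separate multistep preparation, so the total is about ten steps.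
- Comparison: the chosen strategy gives ring B with C2 already a methylene and the C1′ handle in place in a single operation.

Key step: step 3

Remark on the chemistry: the farnesyl unit is carried as its p-tolyl sulfone, so that the one sulfinate salt 2 serves steps 1 and 6, and commercial 11 is taken to be the geometrically pure (2E,6E) isomer.

## Route

Step 1
Reactants: 1 5-bromo-2-hydroxybenzyl alcohol; 2 sodium p-toluenesulfinate
Product: 3 4-bromo-2-[(4-methylphenyl)sulfonylmethyl]phenol
Conditions: TolSO2Na (1.5 equiv), HCO2H–H2O, 60 °C
Reagents that add atoms: none
Why: Acid-promoted benzylic substitution; the ortho-hydroxybenzyl alcohol ionises with assistance from the phenol oxygen and the sulfur atom of the sulfinate captures the cation to give the thermodynamically preferred sulfone. The excess of sulfinate should outrun Friedel–Crafts self-condensation.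

Step 2
Reactants: 4 methyl 2-(hydroxymethyl)acrylate
Product: 5 methyl 2-[(tert-butoxycarbonyloxy)methyl]acrylate
Conditions: Boc2O, DMAP (5 mol%), CH2Cl2, 0 °C to rt
Reagents that add atoms: di-tert-butyl dicarbonate, CC(C)(C)OC(=O)OC(=O)OC(C)(C)C
Why: DMAP-catalysed O-acylation of a primary allylic alcohol to its tert-butyl carbonate, the standard activation of Morita–Baylis–Hillman alcohols.

Step 3
Reactants: 3 4-bromo-2-[(4-methylphenyl)sulfonylmethyl]phenol; 5 methyl 2-[(tert-butoxycarbonyloxy)methyl]acrylate
Product: 8 methyl 7-bromo-2,5-dihydro-1-benzoxepine-3-carboxylate, via 4-bromo-6-methylidenecyclohexa-2,4-dien-1-one 6 (not isolated), via DABCO allylic ammonium ylide 7 (not isolated)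
Conditions: DABCO (20 mol%), Cs2CO3 (1.5 equiv), 5 (1.5 equiv), MeCN, 0 °C to rt, slow addition of 3
Reagents that add atoms: none
Why: Proposed new method: Cs2CO3 deprotonates 3 and the phenoxide expels p-toluenesulfinate to give the ortho-quinone methide 6, while DABCO adds SN2′ to 5, the carbonate collapses to CO2 and tert-butoxide, and tert-butoxide deprotonates the allylic ammonium salt to the ylide 7. The nitrogen-bearing carbon of 7 adds to the exocyclic CH2 of 6 and forms C4–C5, driven by re-aromatisation to a phenoxide. The phenoxide then attacks the unsubstituted CH2 terminus of the resulting 2-(ammoniomethyl)acrylate in a 7-endo-trig oxa-Michael addition (O1–C2), and the ester enolate expels DABCO to leave C3=C4, so that ring B closes by an intramolecular SN2′ substitution and the amine turns over. The closest known reaction types are the Lewis-base-catalysed annulations of aryl-substituted Morita–Baylis–Hillman carbonates with stabilised ortho-quinone methides and the phosphine-catalysed (3+2) annulations of such carbonates, which finish by the same addition–elimination; the parent methide and the unsubstituted carbonate have not been shown to combine in the (4+3) sense. No stereocentre is created. Attack through the nitrogen-bearing carbon rather than the remote CH2 terminus is expected because the ylide charge is held next to the ammonium centre. Closure to the seven-membered ring rather than 5-exo-tet displacement of DABCO at C4 is expected because SN2 displacement of a bulky quaternary ammonium group at a secondary carbon is slow, whereas SN2′ attack at an unhindered CH2 terminus is the normal reactivity of amine-activated carbonates of this kind. Slow addition of 3 keeps 6 dilute so that its self-condensation does not compete.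

Step 4
Reactants: 8 methyl 7-bromo-2,5-dihydro-1-benzoxepine-3-carboxylate
Product: 9 (7-bromo-2,5-dihydro-1-benzoxepin-3-yl)methanol
Conditions: i-Bu2AlH (2.5 equiv), CH2Cl2, −78 °C; aq. potassium sodium tartrate
Reagents that add atoms: none
Why: 1,2-Reduction of an α,β-unsaturated ester by an aluminium hydride should give the allylic alcohol and leave the aryl bromide, the allyl aryl ether and the position of C3=C4 untouched.

Step 5
Reactants: 9 (7-bromo-2,5-dihydro-1-benzoxepin-3-yl)methanol
Product: 10 7-bromo-3-(bromomethyl)-2,5-dihydro-1-benzoxepine
Conditions: CBr4, PPh3, CH2Cl2, 0 °C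
Reagents that add atoms: carbon tetrabromide, BrC(Br)(Br)Br
Why: Appel bromination of a primary allylic alcohol under neutral conditions; SN2 displacement of the oxyphosphonium group at the primary carbon should keep C3=C4 in place.

Step 6
Reactants: 11 (2E,6E)-farnesyl bromide; 2 sodium p-toluenesulfinate
Product: 12 (2E,6E)-farnesyl p-tolyl sulfone, that is 1-methyl-4-{[(2E,6E)-3,7,11-trimethyldodeca-2,6,10-trien-1-yl]sulfonyl}benzene
Conditions: TolSO2Na, DMF, rt
Reagents that add atoms: none
Why: SN2 S-alkylation of the sulfinate by a primary allylic bromide in a dipolar aprotic solvent; the primary sulfone is also the thermodynamic regioisomer and both E alkenes are not involved.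

Step 7
Reactants: 12 (2E,6E)-farnesyl p-tolyl sulfone; 10 7-bromo-3-(bromomethyl)-2,5-dihydro-1-benzoxepine
Product: 14 7-bromo-3-{(3E,7E)-4,8,12-trimethyl-2-[(4-methylphenyl)sulfonyl]trideca-3,7,11-trien-1-yl}-2,5-dihydro-1-benzoxepine (racemic at C2′), via lithiated farnesyl p-tolyl sulfone 13 (not isolated)
Conditions: n-BuLi (1.05 equiv), THF, −78 °C; then 10, −78 to −20 °C
Reagents that add atoms: none
Why: n-BuLi removes the allylic α-sulfonyl proton of 12 and the carbanion 13 alkylates through its α-carbon by SN2 at the primary allylic CH2Br of 10, a sulfone-mediated allyl–allyl coupling of the Julia/Biellmann kind that forms C1′–C2′. The new stereocentre at C2′ forms as a racemate and is erased in step 9. No free alkyllithium is left when 10 is added, so the aryl bromide should not undergo exchange.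

Step 8
Reactants: 14 7-bromo-3-{(3E,7E)-4,8,12-trimethyl-2-[(4-methylphenyl)sulfonyl]trideca-3,7,11-trien-1-yl}-2,5-dihydro-1-benzoxepine
Product: 15 3-{(3E,7E)-4,8,12-trimethyl-2-[(4-methylphenyl)sulfonyl]trideca-3,7,11-trien-1-yl}-2,5-dihydro-1-benzoxepine-7-carboxylic acid (racemic at C2′)
Conditions: Pd(OAc)2 (5 mol%), Xantphos (10 mol%), CO (1 atm), H2O, Et3N, 1,4-dioxane, 80 °C; then dilute aq. citric acid
Reagents that add atoms: carbon monoxide, [C-]#[O+]; water, O
Why: Palladium-catalysed hydroxycarbonylation of an aryl bromide: oxidative addition of zerovalent palladium into C7–Br, CO insertion and hydrolysis of the acylpalladium should give the benzoic acid. Under CO the aryl bromide is expected to react faster than the allylic sulfone or the allyl aryl ether is ionised.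

Step 9
Reactants: 15 3-{(3E,7E)-4,8,12-trimethyl-2-[(4-methylphenyl)sulfonyl]trideca-3,7,11-trien-1-yl}-2,5-dihydro-1-benzoxepine-7-carboxylic acid
Product: 16 callophycoic acid F, 3-[(3E,7E)-4,8,12-trimethyltrideca-3,7,11-trien-1-yl]-2,5-dihydro-1-benzoxepine-7-carboxylic acid
Conditions: PdCl2(dppp) (5 mol%), LiBHEt3 (4 equiv), THF, 0 °C; then dilute aq. HCl
Reagents that add atoms: none
Why: Palladium-catalysed hydride reduction of an allylic sulfone: zerovalent palladium ionises C2′–S to a π-allyl complex and hydride from LiBHEt3 is delivered to the less substituted terminus C2′, so C3′=C4′ should stay in place. The E geometry should be kept because syn/anti exchange would have to pass through the tertiary σ-allyl at C4′. The first equivalent of hydride turns the acid into its lithium carboxylate, which should be inert to LiBHEt3 at 0 °C.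

## Compound list

1 | 5-bromo-2-hydroxybenzyl alcohol | OCc1cc(Br)ccc1O | starting material
2 | sodium p-toluenesulfinate | Cc1ccc(cc1)S(=O)[O-].[Na+] | starting material
3 | 4-bromo-2-[(4-methylphenyl)sulfonylmethyl]phenol | Cc1ccc(cc1)S(=O)(=O)Cc1cc(Br)ccc1O | intermediate
4 | methyl 2-(hydroxymethyl)acrylate | C=C(CO)C(=O)OC | starting material
5 | methyl 2-[(tert-butoxycarbonyloxy)methyl]acrylate | COC(=O)C(=C)COC(=O)OC(C)(C)C | intermediate
6 | 4-bromo-6-methylidenecyclohexa-2,4-dien-1-one, the ortho-quinone methide formed in the flask and not isolated | C=C1C=C(Br)C=CC1=O | intermediate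
7 | DABCO allylic ammonium ylide: 1-[2-(methoxycarbonyl)prop-2-en-1-yl]-1,4-diazabicyclo[2.2.2]octan-1-ium deprotonated at the N-bound carbon, a zwitterion formed in the flask and not isolated | COC(=O)C(=C)[CH-][N+]12CCN(CC1)CC2 | intermediate
8 | methyl 7-bromo-2,5-dihydro-1-benzoxepine-3-carboxylate | COC(=O)C1=CCc2cc(Br)ccc2OC1 | intermediate
9 | (7-bromo-2,5-dihydro-1-benzoxepin-3-yl)methanol | OCC1=CCc2cc(Br)ccc2OC1 | intermediate
10 | 7-bromo-3-(bromomethyl)-2,5-dihydro-1-benzoxepine | BrCC1=CCc2cc(Br)ccc2OC1 | intermediate
11 | (2E,6E)-farnesyl bromide | CC(C)=CCC/C(C)=C/CC/C(C)=C/CBr | starting material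
12 | (2E,6E)-farnesyl p-tolyl sulfone | CC(C)=CCC/C(C)=C/CC/C(C)=C/CS(=O)(=O)c1ccc(C)cc1 | intermediate
13 | lithiated (2E,6E)-farnesyl p-tolyl sulfone, the α-sulfonyl carbanion as its lithium salt, formed in the flask and not isolated | CC(C)=CCC/C(C)=C/CC/C(C)=C/[CH-]S(=O)(=O)c1ccc(C)cc1.[Li+] | intermediate
14 | 7-bromo-3-{(3E,7E)-4,8,12-trimethyl-2-[(4-methylphenyl)sulfonyl]trideca-3,7,11-trien-1-yl}-2,5-dihydro-1-benzoxepine (racemic at C2′) | CC(C)=CCC/C(C)=C/CC/C(C)=C/C(CC1=CCc2cc(Br)ccc2OC1)S(=O)(=O)c1ccc(C)cc1 | intermediate
15 | 3-{(3E,7E)-4,8,12-trimethyl-2-[(4-methylphenyl)sulfonyl]trideca-3,7,11-trien-1-yl}-2,5-dihydro-1-benzoxepine-7-carboxylic acid (racemic at C2′) | CC(C)=CCC/C(C)=C/CC/C(C)=C/C(CC1=CCc2cc(C(=O)O)ccc2OC1)S(=O)(=O)c1ccc(C)cc1 | intermediate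
16 | callophycoic acid F | CC(C)=CCC/C(C)=C/CC/C(C)=C/CCC1=CCc2cc(C(=O)O)ccc2OC1 | target

## Step count and least certain steps

Total: 9 steps. Longest linear sequence: 7 steps (steps 1, 3, 4, 5, 7, 8 and 9, from 1 to 16).

**Step 3 (key step).** Four things may go wrong. The zwitterion may close by direct displacement of the ammonium group at C4 to give a five-membered ring, or the ylide may attack through its remote CH2 terminus and move the alkene to C2=C3. The phenoxide of 3 may be O-allylated by the allylic ammonium salt before it has lost sulfinate, because a primary benzylic sulfone eliminates more slowly than the aryl-substituted ones usually used. The unstabilised methide 6 may self-condense. Prolonged exposure of 8 to base may move C3=C4 towards ring A through deprotonation at C5.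

The fallback replaces the annulation by ring-closing metathesis and sets out from 4. PBr3 in Et2O at 0 °C should give methyl 2-(bromomethyl)acrylate F1. F1 would O-alkylate purchased 2-allyl-4-bromophenol F2 (K2CO3, acetone, rt) to give methyl 2-[(2-allyl-4-bromophenoxy)methyl]acrylate F3. Treating F3 with the second-generation Grubbs catalyst in CH2Cl2 at 40 °C should close ring B between the allyl CH and the acrylate carbon with loss of ethene. This is the established metathesis route from 2-allylphenyl allyl ethers to 2,5-dihydro-1-benzoxepines, and it comes back to the route at 8.

**Step 9.** Three things may go wrong. Hydride may be delivered to the tertiary allyl terminus, which transposes the alkene, or the E geometry may erode. Zerovalent palladium may ionise the ring allyl aryl ether O1–C2–C3=C4, which leads to reductive ring opening. The lithium carboxylate may be poorly soluble and slow the reaction.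

The fallback avoids the sulfone altogether and sets out from 10. Purchased (2E,6E)-farnesyl chloride F4 is converted with activated barium (from BaI2 and lithium biphenylide, THF, −78 °C) into (2E,6E)-farnesylbarium chloride F5. Allylbarium reagents couple with allylic halides at the α-carbon with retention of alkene geometry, so adding 10 at −78 °C should give 7-bromo-3-[(3E,7E)-4,8,12-trimethyltrideca-3,7,11-trien-1-yl]-2,5-dihydro-1-benzoxepine F6. Bromine–lithium exchange on F6 (t-BuLi, 2 equiv, THF, −78 °C), carboxylation with CO2 and acidification come back to the route at 16.

**Step 8.** At 80 °C zerovalent palladium may ionise the allylic sulfone or the allyl aryl ether, which would scramble C3′=C4′ or substitute the allyl unit, and protodebromination may compete.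

The fallback moves the carboxylation ahead of the coupling and sets out from 9. Deprotonation of the hydroxyl with n-BuLi (1 equiv), bromine–lithium exchange with t-BuLi (2 equiv, THF, −78 °C) and a CO2 quench should give 3-(hydroxymethyl)-2,5-dihydro-1-benzoxepine-7-carboxylic acid F7. MeI and KHCO3 in DMF should then give methyl 3-(hydroxymethyl)-2,5-dihydro-1-benzoxepine-7-carboxylate F8, and CBr4 with PPh3 should give methyl 3-(bromomethyl)-2,5-dihydro-1-benzoxepine-7-carboxylate F9. Alkylation of 13 with F9 at −78 °C, where the allylic bromide should react far faster than the ester, should give methyl 3-{(3E,7E)-4,8,12-trimethyl-2-[(4-methylphenyl)sulfonyl]trideca-3,7,11-trien-1-yl}-2,5-dihydro-1-benzoxepine-7-carboxylate F10. Saponification of F10 with LiOH in THF–MeOH–H2O comes back to the route at 15.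

**Step 1.** Under acid the hydroxybenzyl cation may alkylate the free ortho position of another phenol ring (oligomerisation), or the primary alcohol may ionise too slowly.

The fallback separates activation from substitution and sets out from 1. Me3SiBr in CHCl3 at rt should give 4-bromo-2-(bromomethyl)phenol F11. SN2 displacement of the bromide of F11 by 2 in DMF at rt, without acid, comes back to the route at 3.

## Further compounds

F1 | step 3 | methyl 2-(bromomethyl)acrylate | C=C(CBr)C(=O)OC
F2 | step 3 | 2-allyl-4-bromophenol | C=CCc1cc(Br)ccc1O
F3 | step 3 | methyl 2-[(2-allyl-4-bromophenoxy)methyl]acrylate | COC(=O)C(=C)COc1ccc(Br)cc1CC=C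
F4 | step 9 | (2E,6E)-farnesyl chloride | CC(C)=CCC/C(C)=C/CC/C(C)=C/CCl
F5 | step 9 | (2E,6E)-farnesylbarium chloride | CC(C)=CCC/C(C)=C/CC/C(C)=C/C[Ba]Cl
F6 | step 9 | 7-bromo-3-[(3E,7E)-4,8,12-trimethyltrideca-3,7,11-trien-1-yl]-2,5-dihydro-1-benzoxepine | CC(C)=CCC/C(C)=C/CC/C(C)=C/CCC1=CCc2cc(Br)ccc2OC1
F7 | step 8 | 3-(hydroxymethyl)-2,5-dihydro-1-benzoxepine-7-carboxylic acid | OCC1=CCc2cc(C(=O)O)ccc2OC1
F8 | step 8 | methyl 3-(hydroxymethyl)-2,5-dihydro-1-benzoxepine-7-carboxylate | OCC1=CCc2cc(C(=O)OC)ccc2OC1
F9 | step 8 | methyl 3-(bromomethyl)-2,5-dihydro-1-benzoxepine-7-carboxylate | BrCC1=CCc2cc(C(=O)OC)ccc2OC1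
F10 | step 8 | methyl 3-{(3E,7E)-4,8,12-trimethyl-2-[(4-methylphenyl)sulfonyl]trideca-3,7,11-trien-1-yl}-2,5-dihydro-1-benzoxepine-7-carboxylate (racemic at C2′) | CC(C)=CCC/C(C)=C/CC/C(C)=C/C(CC1=CCc2cc(C(=O)OC)ccc2OC1)S(=O)(=O)c1ccc(C)cc1
F11 | step 1 | 4-bromo-2-(bromomethyl)phenol | Oc1ccc(Br)cc1CBr
A1 | alternative 1 | methyl 4-hydroxy-3-vinylbenzoate | COC(=O)c1ccc(O)c(C=C)c1
A2 | alternative 1 | trimethyl[(5E,9E)-6,10,14-trimethylpentadeca-5,9,13-trien-1-yn-1-yl]silane | CC(C)=CCC/C(C)=C/CC/C(C)=C/CCC#C[Si](C)(C)C
A3 | alternative 1 | methyl 3-[(3E,7E)-4,8,12-trimethyltrideca-3,7,11-trienyl]-2-(trimethylsilyl)-1-benzoxepine-7-carboxylate | CC(C)=CCC/C(C)=C/CC/C(C)=C/CCC1=C([Si](C)(C)C)Oc2ccc(C(=O)OC)cc2C=C1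
A4 | alternative 2 | methyl 2-chloro-3-(trimethylsilyl)-4-{[(trifluoromethyl)sulfonyl]oxy}benzoate | COC(=O)c1ccc(OS(=O)(=O)C(F)(F)F)c([Si](C)(C)C)c1Cl
A5 | alternative 2 | 2-ethenyl-2-[(3E,7E)-4,8,12-trimethyltrideca-3,7,11-trien-1-yl]oxirane (racemic) | CC(C)=CCC/C(C)=C/CC/C(C)=C/CCC1(C=C)CO1
A6 | alternative 2 | methyl 6-chloro-3-[(3E,7E)-4,8,12-trimethyltrideca-3,7,11-trienyl]-2,5-dihydro-1-benzoxepine-7-carboxylate | CC(C)=CCC/C(C)=C/CC/C(C)=C/CCC1=CCc2c(Cl)c(C(=O)OC)ccc2OC1
A7 | alternative 3 | methyl 4H-chromene-6-carboxylate | COC(=O)c1ccc2OC=CCc2c1
A8 | alternative 3 | gem-dibromocyclopropane formed across C2=C3 of A7 (racemic, cis-fused) | COC(=O)c1ccc2OC3C(Cc2c1)C3(Br)Br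
A9 | alternative 3 | methyl 3-bromo-2-methoxy-2,5-dihydro-1-benzoxepine-7-carboxylate (racemic at C2) | COC1Oc2ccc(C(=O)OC)cc2CC=C1Br
A10 | alternative 3 | 9-[(3E,7E)-4,8,12-trimethyltrideca-3,7,11-trien-1-yl]-9-borabicyclo[3.3.1]nonane | CC(C)=CCC/C(C)=C/CC/C(C)=C/CCB1C2CCCC1CCC2
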